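**Retrosynthetic overview**
1. Target ⇐ acetonide/TBS‑protected pentaol, freed in one mild acid step.
2. C9–OH and the C8 stereocentre ⇐ anti‑selective hydroboration–oxidation of a 2‑aryloxy allylic alcohol, with C7 controlling C8.
3. Key C7–C8 bond ⇐ catalytic enantioselective addition of a 1‑(aryloxy)vinyl metal to the ring A aldehyde. This is an acyl anion equivalent: C8, an oxygen‑bearing carbon, is the nucleophile and already carries ring B. The step sets C7.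
4. Vinyl ether ⇐ 4‑allyl‑2,6‑dimethoxyphenol (hydroboration, O‑vinylation, silylation); aldehyde ⇐ vanillin + 2,2‑dimethyl‑1,3‑dioxan‑5‑ol (Mitsunobu).
5. Ring formation: none. Ring A (from vanillin), ring B (from the allylphenol) and the dioxane protecting ring are bought intact.

Assumption: the SMILES is read as the (7R,8S)‑erythro isomer (C7 = benzylic carbinol, C8 = aryloxy carbon, C9 = CH2OH); (−)‑MIB, TEEDA, 9‑BBN and the trivinylboroxine–pyridine complex are bought reagents.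

**Step 1**
Reactants: 1 4‑allyl‑2,6‑dimethoxyphenol
Product: 3 4‑(3‑hydroxypropyl)‑2,6‑dimethoxyphenol, via bis(9‑BBN) adduct 2 (not isolated)
Conditions: 9‑BBN (2.2 equiv), THF, 0 °C → rt; then 3 M NaOH, 30% H2O2, 0 °C
Reagents that add atoms: hydrogen peroxide (OO)
Why: Anti‑Markovnikov hydroboration–oxidation of the terminal alkene with 9‑BBN gives the primary alcohol; the phenol is only transiently O‑borylated and is freed on work‑up, and no stereocentre is formed.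

**Step 2**
Reactants: 3 4‑(3‑hydroxypropyl)‑2,6‑dimethoxyphenol
Product: 4 3‑[4‑(ethenyloxy)‑3,5‑dimethoxyphenyl]propan‑1‑ol
Conditions: 2,4,6‑trivinylcyclotriboroxane·pyridine (0.7 equiv), Cu(OAc)2 (1 equiv), pyridine, CH2Cl2, O2 (air) as terminal oxidant, rt
Reagents that add atoms: 2,4,6‑trivinylcyclotriboroxane–pyridine complex (C=CB1OB(C=C)OB(C=C)O1.c1ccncc1)
Why: Chan–Lam oxidative O‑vinylation, in which vinyl passes from boron to divalent copper and C–O reductive elimination occurs from trivalent copper, is selective for the acidic phenol over the aliphatic alcohol.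

**Step 3**
Reactants: 4 3‑[4‑(ethenyloxy)‑3,5‑dimethoxyphenyl]propan‑1‑ol
Product: 5 tert‑butyl{3‑[4‑(ethenyloxy)‑3,5‑dimethoxyphenyl]propoxy}dimethylsilane
Conditions: TBSCl, imidazole, DMF, 0 °C → rt
Reagents that add atoms: tert‑butyldimethylsilyl chloride (CC(C)(C)[Si](C)(C)Cl)
Why: Standard silylation of the only free hydroxyl removes the acidic proton before the organolithium step and leaves the base‑stable aryl vinyl ether untouched.

**Step 4**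
Reactants: 6 vanillin (4‑hydroxy‑3‑methoxybenzaldehyde); 7 2,2‑dimethyl‑1,3‑dioxan‑5‑ol
Product: 8 4‑[(2,2‑dimethyl‑1,3‑dioxan‑5‑yl)oxy]‑3‑methoxybenzaldehyde
Conditions: PPh3, DIAD, THF, 0 → 50 °C
Reagents that add atoms: none
Why: Mitsunobu etherification, in which the acidic phenol of vanillin (pKa about 7.4) displaces the activated secondary alcohol by SN2; the inversion at C5 of the dioxane has no stereochemical consequence because that carbon lies on a mirror plane, and the aldehyde is inert.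

**Step 5 (key step)**
Reactants: 5 tert‑butyl{3‑[4‑(ethenyloxy)‑3,5‑dimethoxyphenyl]propoxy}dimethylsilane; 8 4‑[(2,2‑dimethyl‑1,3‑dioxan‑5‑yl)oxy]‑3‑methoxybenzaldehyde
Product: 12 (1R)‑2‑[4‑(3‑{[tert‑butyl(dimethyl)silyl]oxy}propyl)‑2,6‑dimethoxyphenoxy]‑1‑{4‑[(2,2‑dimethyl‑1,3‑dioxan‑5‑yl)oxy]‑3‑methoxyphenyl}prop‑2‑en‑1‑ol, via 1‑(aryloxy)vinyllithium 9 (not isolated), via 1‑(aryloxy)vinylzinc chloride 10 (not isolated), via butyl[1‑(aryloxy)vinyl]zinc 11 (not isolated)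
Conditions: 5 (1.5 equiv), t‑BuLi, THF, −78 → −40 °C; ZnCl2, then n‑BuLi, −78 → 0 °C; solvent switch to toluene, TEEDA (N,N,N′,N′‑tetraethylethylenediamine), (−)‑MIB (10 mol %), then 8, 0 °C; pH 7 aqueous quench, Et3N‑deactivated silica
Reagents that add atoms: none
Why: Proposed new method: t‑BuLi removes the α‑vinyl proton of 5 (the ortho‑methoxy group chelates lithium, and the blocked, electron‑rich ring resists ortho‑lithiation and Smiles‑type aryl migration) to give the acyl anion equivalent 9, which after transmetalation to the mixed alkenyl(alkyl)zinc 11 should transfer its sp2 carbon C8 to the Si face of aldehyde 8 through the amino‑alkoxide‑bridged dizinc (Noyori‑type) transition state of (2S)‑(−)‑3‑exo‑morpholinoisoborneol, setting C7 as R, while TEEDA sequesters LiCl to suppress the racemic background; the closest known reaction types are the MIB‑catalysed asymmetric addition of alkenyl‑ and aryl(alkyl)zinc reagents made from organolithiums to aromatic aldehydes and the racemic addition of 1‑alkoxyvinyllithiums to aldehydes.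

**Step 6**
Reactants: 12 the (1R)‑2‑aryloxy allylic alcohol from step 5
Product: 14 (1R,2S)‑2‑[4‑(3‑{[tert‑butyl(dimethyl)silyl]oxy}propyl)‑2,6‑dimethoxyphenoxy]‑1‑{4‑[(2,2‑dimethyl‑1,3‑dioxan‑5‑yl)oxy]‑3‑methoxyphenyl}propane‑1,3‑diol, via bis(9‑BBN) adduct 13 (not isolated)
Conditions: 9‑BBN (3 equiv), THF, 0 °C → rt; then 30% H2O2, 2 M NaOH, 0 °C
Reagents that add atoms: hydrogen peroxide (OO)
Why: Substrate‑controlled hydroboration–oxidation (Still–Barrish/Houk model, as known for 2‑alkoxy allylic alcohols made from 1‑alkoxyvinyllithiums) puts boron on the terminal carbon and delivers hydrogen to C8 anti to the C7 aryl group in the conformer with C7–H eclipsing the alkene, so C8 becomes S (7,8‑anti, erythro), and oxidation with retention gives the C9 alcohol.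

**Step 7**
Reactants: 14 the protected (1R,2S)‑diol from step 6
Product: 15 (1R,2S)‑1‑{4‑[(1,3‑dihydroxypropan‑2‑yl)oxy]‑3‑methoxyphenyl}‑2‑[4‑(3‑hydroxypropyl)‑2,6‑dimethoxyphenoxy]propane‑1,3‑diol
Conditions: AcOH/THF/H2O (3:1:1), 40 °C
Reagents that add atoms: none
Why: Mild aqueous acid hydrolysis cleaves the isopropylidene acetal and the primary TBS ether in one operation, while acetic acid is too weak to ionise the benzylic C7 alcohol, so both stereocentres are kept.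

**Compound list**
1 | 4‑allyl‑2,6‑dimethoxyphenol | C=CCc1cc(OC)c(O)c(OC)c1 | starting material
2 | 9‑{3‑[4‑(9‑borabicyclo[3.3.1]nonan‑9‑yloxy)‑3,5‑dimethoxyphenyl]propyl}‑9‑borabicyclo[3.3.1]nonane | COc1cc(CCCB2C3CCCC2CCC3)cc(OC)c1OB1C2CCCC1CCC2 | intermediate
3 | 4‑(3‑hydroxypropyl)‑2,6‑dimethoxyphenol | COc1cc(CCCO)cc(OC)c1O | intermediate
4 | 3‑[4‑(ethenyloxy)‑3,5‑dimethoxyphenyl]propan‑1‑ol | COc1cc(CCCO)cc(OC)c1OC=C | intermediate
5 | tert‑butyl{3‑[4‑(ethenyloxy)‑3,5‑dimethoxyphenyl]propoxy}dimethylsilane | COc1cc(CCCO[Si](C)(C)C(C)(C)C)cc(OC)c1OC=C | intermediate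
6 | vanillin | COc1cc(C=O)ccc1O | starting material
7 | 2,2‑dimethyl‑1,3‑dioxan‑5‑ol | CC1(C)OCC(O)CO1 | starting material
8 | 4‑[(2,2‑dimethyl‑1,3‑dioxan‑5‑yl)oxy]‑3‑methoxybenzaldehyde | COc1cc(C=O)ccc1OC1COC(C)(C)OC1 | intermediate
9 | {1‑[4‑(3‑TBSO‑propyl)‑2,6‑dimethoxyphenoxy]ethenyl}lithium | [Li]C(=C)Oc1c(OC)cc(CCCO[Si](C)(C)C(C)(C)C)cc1OC | intermediate
10 | chloro{1‑[4‑(3‑TBSO‑propyl)‑2,6‑dimethoxyphenoxy]ethenyl}zinc | Cl[Zn]C(=C)Oc1c(OC)cc(CCCO[Si](C)(C)C(C)(C)C)cc1OC | intermediate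
11 | butyl{1‑[4‑(3‑TBSO‑propyl)‑2,6‑dimethoxyphenoxy]ethenyl}zinc | CCCC[Zn]C(=C)Oc1c(OC)cc(CCCO[Si](C)(C)C(C)(C)C)cc1OC | intermediate
12 | (1R)‑2‑[4‑(3‑{[tert‑butyl(dimethyl)silyl]oxy}propyl)‑2,6‑dimethoxyphenoxy]‑1‑{4‑[(2,2‑dimethyl‑1,3‑dioxan‑5‑yl)oxy]‑3‑methoxyphenyl}prop‑2‑en‑1‑ol | COc1cc([C@@H](O)C(=C)Oc2c(OC)cc(CCCO[Si](C)(C)C(C)(C)C)cc2OC)ccc1OC1COC(C)(C)OC1 | intermediate
13 | (1R,2S)‑bis(9‑BBN) adduct of 12 (C7–O–BBN borinate, C9–BBN alkylborane) | COc1cc([C@@H](OB2C3CCCC2CCC3)[C@H](CB2C3CCCC2CCC3)Oc2c(OC)cc(CCCO[Si](C)(C)C(C)(C)C)cc2OC)ccc1OC1COC(C)(C)OC1 | intermediate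
14 | (1R,2S)‑2‑[4‑(3‑{[tert‑butyl(dimethyl)silyl]oxy}propyl)‑2,6‑dimethoxyphenoxy]‑1‑{4‑[(2,2‑dimethyl‑1,3‑dioxan‑5‑yl)oxy]‑3‑methoxyphenyl}propane‑1,3‑diol | COc1cc([C@@H](O)[C@H](CO)Oc2c(OC)cc(CCCO[Si](C)(C)C(C)(C)C)cc2OC)ccc1OC1COC(C)(C)OC1 | intermediate
15 | (1R,2S)‑1‑{4‑[(1,3‑dihydroxypropan‑2‑yl)oxy]‑3‑methoxyphenyl}‑2‑[4‑(3‑hydroxypropyl)‑2,6‑dimethoxyphenoxy]propane‑1,3‑diol | COc1cc([C@@H](O)[C@H](CO)Oc2c(OC)cc(CCCO)cc2OC)ccc1OC(CO)CO | target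

**Totals**
Total steps: 7. Longest linear sequence: 6 steps (1 → 3 → 4 → 5 → 12 → 14 → 15).

**Three steps most likely to fail, with fallbacks**

Step 5. The vinyl anion may decompose (α‑elimination of aryloxide), or the zinc addition may be slow or poorly enantioselective. The fallback keeps an acyl‑anion C7–C8 coupling but reverses the roles and lets an enzyme set the stereocentre. It sets out from aldehyde 8 and comes back at 14.
- Benzaldehyde lyase (thiamine diphosphate, MgSO4, phosphate buffer pH 8, DMSO cosolvent, 30 °C) converts 8 into its enzyme‑bound Breslow intermediate, which adds to (benzyloxy)acetaldehyde to give (2R)‑3‑(benzyloxy)‑1‑{4‑[(2,2‑dimethyl‑1,3‑dioxan‑5‑yl)oxy]‑3‑methoxyphenyl}‑2‑hydroxypropan‑1‑one F1.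
- Phenol 3 is silylated on its primary alcohol (TBSCl, imidazole) to 4‑(3‑{[tert‑butyl(dimethyl)silyl]oxy}propyl)‑2,6‑dimethoxyphenol F2.
- Mitsunobu coupling of F1 with F2 (PPh3, DIAD) forms the aryl ether with inversion, giving (2S)‑3‑(benzyloxy)‑2‑[4‑(3‑{[tert‑butyl(dimethyl)silyl]oxy}propyl)‑2,6‑dimethoxyphenoxy]‑1‑{4‑[(2,2‑dimethyl‑1,3‑dioxan‑5‑yl)oxy]‑3‑methoxyphenyl}propan‑1‑one F3.
- Chelation‑controlled reduction with Zn(BH4)2 (Et2O, −20 °C) gives the erythro alcohol (1R,2S)‑3‑(benzyloxy)‑2‑[4‑(3‑{[tert‑butyl(dimethyl)silyl]oxy}propyl)‑2,6‑dimethoxyphenoxy]‑1‑{4‑[(2,2‑dimethyl‑1,3‑dioxan‑5‑yl)oxy]‑3‑methoxyphenyl}propan‑1‑ol F4.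
- Hydrogenolysis of the benzyl ether (H2, Pd/C, EtOAc) returns to the route at 14.

Step 6. The β‑aryloxy alkylborane may eliminate aryloxide, and the anti selectivity is by analogy with alkyl enol ethers and may be modest. The fallback sets out from 12 and replaces substrate control by a catalyst‑controlled copper–boryl protoboration: B2pin2, MeOH, CuCl, NaOt‑Bu and the matched enantiomer of DTBM‑SEGPHOS. The monovalent copper boryl puts boron on C9 and copper on C8, and methanol protonates C8. This gives the stable pinacol boronate (1R,2S)‑2‑[4‑(3‑{[tert‑butyl(dimethyl)silyl]oxy}propyl)‑2,6‑dimethoxyphenoxy]‑1‑{4‑[(2,2‑dimethyl‑1,3‑dioxan‑5‑yl)oxy]‑3‑methoxyphenyl}‑3‑(4,4,5,5‑tetramethyl‑1,3,2‑dioxaborolan‑2‑yl)propan‑1‑ol F5. Oxidation (H2O2, NaOH, 0 °C) comes back at 14.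

Step 2. Chan–Lam vinylation of a phenol flanked by two methoxy groups may be sluggish. The fallback sets out from phenol 3: O‑alkylation with 1,2‑dibromoethane (K2CO3, acetone, reflux) gives 3‑[4‑(2‑bromoethoxy)‑3,5‑dimethoxyphenyl]propan‑1‑ol F6, and E2 elimination (KOt‑Bu, DMSO, rt) comes back at vinyl ether 4.

**Further compounds**
F1 | step 5 | (2R)‑3‑(benzyloxy)‑1‑{4‑[(2,2‑dimethyl‑1,3‑dioxan‑5‑yl)oxy]‑3‑methoxyphenyl}‑2‑hydroxypropan‑1‑one | COc1cc(C(=O)[C@H](O)COCc2ccccc2)ccc1OC1COC(C)(C)OC1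
F2 | step 5 | 4‑(3‑{[tert‑butyl(dimethyl)silyl]oxy}propyl)‑2,6‑dimethoxyphenol | COc1cc(CCCO[Si](C)(C)C(C)(C)C)cc(OC)c1O
F3 | step 5 | (2S)‑3‑(benzyloxy)‑2‑[4‑(3‑{[tert‑butyl(dimethyl)silyl]oxy}propyl)‑2,6‑dimethoxyphenoxy]‑1‑{4‑[(2,2‑dimethyl‑1,3‑dioxan‑5‑yl)oxy]‑3‑methoxyphenyl}propan‑1‑one | COc1cc(C(=O)[C@H](COCc2ccccc2)Oc2c(OC)cc(CCCO[Si](C)(C)C(C)(C)C)cc2OC)ccc1OC1COC(C)(C)OC1
F4 | step 5 | (1R,2S)‑3‑(benzyloxy)‑2‑[4‑(3‑{[tert‑butyl(dimethyl)silyl]oxy}propyl)‑2,6‑dimethoxyphenoxy]‑1‑{4‑[(2,2‑dimethyl‑1,3‑dioxan‑5‑yl)oxy]‑3‑methoxyphenyl}propan‑1‑ol | COc1cc([C@@H](O)[C@H](COCc2ccccc2)Oc2c(OC)cc(CCCO[Si](C)(C)C(C)(C)C)cc2OC)ccc1OC1COC(C)(C)OC1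
F5 | step 6 | (1R,2S)‑2‑[4‑(3‑{[tert‑butyl(dimethyl)silyl]oxy}propyl)‑2,6‑dimethoxyphenoxy]‑1‑{4‑[(2,2‑dimethyl‑1,3‑dioxan‑5‑yl)oxy]‑3‑methoxyphenyl}‑3‑(4,4,5,5‑tetramethyl‑1,3,2‑dioxaborolan‑2‑yl)propan‑1‑ol | COc1cc([C@@H](O)[C@H](CB2OC(C)(C)C(C)(C)O2)Oc2c(OC)cc(CCCO[Si](C)(C)C(C)(C)C)cc2OC)ccc1OC1COC(C)(C)OC1
F6 | step 2 | 3‑[4‑(2‑bromoethoxy)‑3,5‑dimethoxyphenyl]propan‑1‑ol | COc1cc(CCCO)cc(OC)c1OCCBr
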